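Per minute is the unit I reckon in: I follow one molecule of substrate and ask how likely it is, each minute, to move on.

the same everywhere: substrate 0.12 M
- winter: partner 0.057 M; temperature 30 °C; run made earlier
- autumn: partner 0.086 M; temperature 50 °C; run made earlier
- south: partner 0.114 M; temperature 35 °C; time 12 min
- south-east: partner 0.114 M; temperature 65 °C; time 12 min
- south-west: partner 0.114 M; temperature 50 °C; time 12 min
- winter (time / min: product / %, substrate / %): 0.667: 0, 90.9; 2.00: 0.6, 79.8; 3.00: 1.0, 74.6; 5.00: 3.0, 69.3; 8.00: 6.8, 65.7; 10.0: 9.2, 63.3
- autumn (time / min: product / %, substrate / %): 0.417: 1.8, 78.1; 0.667: 1.5, 76.6; 1.00: 4.0, 75.1; 2.00: 9.9, 71.0; 3.00: 14.3, 66.9; 5.00: 24.0, 60.0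

(readings scatter by 0.5 percentage points)
- what was read earlier has a scatter of 0.5 percentage points, one standard deviation
- the flask that comes out highest in amount of product, in percent of the substrate charged, or "all alike" when all lie within 1.5 percentage points (south / south-east / south-west / all alike)
- product at the end, in percent of the substrate charged, south
- product at the end, in percent of the substrate charged, south-east
- product at the end, in percent of the substrate charged, south-west

On the fastest rung, a molecule leaves the substrate for a waiting pool, neither substrate nor product. In the autumn run that pool holds 20.1 % of the charge at 0.417 min, and in the winter run it holds 27.7 % at 5.00 min. The next rung is leaving the pool. Product made per minute, divided by the pool, gives the exit chance, a pseudo-first-order constant. The autumn pool averages 17.6 % over its last readings, so I read an exit chance of 0.268 min⁻¹. The winter pool averages 27.6 %, which gives 0.0449 min⁻¹.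

The two runs differ in partner charge as well as in temperature, so I assume that the chance goes with the partner charge, divide by that charge, and take the logarithm of what remains as straight in temperature. For the partner charge of the three new flasks, 0.114 M, this gives 0.127 min⁻¹ at 35 °C. The mean wait in the pool is then 7.89 min in south, 2.82 min in south-west and, extrapolated, 1.01 min in south-east. The slowest rung is the run itself, 12 min. South-east has the shortest wait, so I commit to south-east. I give no product figures of my own.

The forecast also names south-east, with 30 %, 78 % and 58 % for south, south-east and south-west. Its reading of the runs is “a complex forms first and then turns over slowly”.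

The flask gives 29.7 %, 76.0 % and 57.1 %, with south-east highest.

    substrate ⇌ open intermediate (K = 0.420, k = 0.00480 s⁻¹, Ea = 92.0 kJ mol⁻¹, ΔH = −20.0 kJ mol⁻¹)
    partner → second intermediate (k = 0.00810 s⁻¹, Ea = 74.0 kJ mol⁻¹)
    open intermediate + second intermediate → product (k = 0.0320 L mol⁻¹ s⁻¹, Ea = 65.0 kJ mol⁻¹)
    partner ⇌ dormant form (K = 1.40, k = 0.00850 s⁻¹, Ea = 82.0 kJ mol⁻¹, ΔH = 52.0 kJ mol⁻¹)
    (constants at 35 °C)

South-east moves 5 points with its partner charge at 0.103 M or 0.126 M, other charges and time held, so a run there is what could part from the forecast's figure. The pool is the open intermediate. In south-west it stands at 14.0 % at half time and 9.42 % at the end, so the autumn exit chance gives 19 percentage points of product over the second half, and the flask makes 21 points.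

South read early, at 3.0 min, holds 25.0 % of open intermediate; with that pool held from the start, the exit chance I reckoned for south gives 9.51 % of product. The computed value is lower, 4.87 %.

(The numbers in the tables stem from a simulated flask for substances that don't exist, noise included.)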